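**Plan**
- Retrosynthesis: the benzoate pattern is adjusted last; the cyclohexene is then cut at C1–C2 and C5–C6 (C1 = quaternary carbinol carbon, C7 = its CH2O carbon, C2/C5 = benzoyloxy methines, C3=C4 = alkene, C6 = hydroxy methine).
- Enabling feature: the ring contains a C2–C3=C4–C5 but-2-ene unit with cis oxygens at both ends, facing a C1–C6 unit with two cis oxygens and the extra carbon C7 on C1. This maps onto an (E,E)-1,4-dioxygenated diene and an enediol-type alkene whose carboxyl carbon becomes C7.
- Forward, dienophile: O-benzyl-D-serine 1 → hydroxy acid 2 → cis-dioxolanone 4 (with pivalaldehyde) → alcohol 5 → enolised aldehyde 7 → (Z)-enol benzoate 9. Diene: dienyl diacetate 10 → bis(silyloxy)diene 12.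
- The only carbocycle is closed by the Diels–Alder union of 9 and 12 (step 7). Then: LiAlH4, O7 benzoylation, C1/C6 acetonide, desilylation, O2/O5 benzoylation, ketal hydrolysis.
- Stereochemistry: the serine α-carbon sets the acetal centre (cis-selective acetalisation) and is then erased. The acetal tert-butyl group fixes the alkene face (C1), the (Z)-enol ester fixes C6, and the (E,E)-diene with oxygen-endo approach fixes C2 and C5, so all four ring oxygens end up cis.

Key step: step 7

Remark: locants C1–C7 defined above are used for all ring compounds (the C1 descriptor of 17 and 18 differs from 16 only through CIP priorities); (1E,3E)-buta-1,3-diene-1,4-diyl diacetate 10 is taken as purchasable (otherwise two steps from cyclooctatetraene via Hg(OAc)2 acetoxylation and dimethyl acetylenedicarboxylate cycloaddition/cycloreversion).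

**Route**

Step 1
Reactants: 1 O-benzyl-D-serine
Product: 2 (2R)-3-(benzyloxy)-2-hydroxypropanoic acid
Conditions: NaNO2, 1 M H2SO4, H2O, 0 °C to rt
Reagents that add atoms: water, O
Why: Diazotisation of the α-amino acid with hydrolysis of the diazonium salt should proceed with net retention through carboxylate participation (double inversion), so the (R)-centre of 1 is carried into the α-hydroxy acid.

Step 2
Reactants: 2 (2R)-3-(benzyloxy)-2-hydroxypropanoic acid; 3 pivalaldehyde
Product: 4 (2R,5R)-5-[(benzyloxy)methyl]-2-tert-butyl-1,3-dioxolan-4-one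
Conditions: 3 (1.5 equiv), TsOH·H2O (cat.), H2SO4 (cat.), pentane, reflux, Dean–Stark; cis isomer purified by crystallisation or chromatography
Reagents that add atoms: none
Why: Acid-catalysed acetalisation of an α-hydroxy acid with pivalaldehyde under azeotropic water removal should favour the cis-2,5-disubstituted dioxolanone, so the (R)-centre of 2 sets the new acetal centre as (2R), and the minor trans isomer must be removed because its acetal centre has the opposite sense.

Step 3
Reactants: 4 (2R,5R)-5-[(benzyloxy)methyl]-2-tert-butyl-1,3-dioxolan-4-one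
Product: 5 (2R,5R)-2-tert-butyl-5-(hydroxymethyl)-1,3-dioxolan-4-one
Conditions: H2 (1 atm), 10% Pd/C, EtOAc, rt
Reagents that add atoms: none
Why: Hydrogenolysis of the benzyl ether under neutral conditions should leave the acetal and the lactone untouched.

Step 4
Reactants: 5 (2R,5R)-2-tert-butyl-5-(hydroxymethyl)-1,3-dioxolan-4-one
Product: 7 (2R)-2-tert-butyl-5-(hydroxymethylidene)-1,3-dioxolan-4-one, via formyl lactone 6 (not isolated)
Conditions: (COCl)2 (1.05 equiv), DMSO, CH2Cl2, −78 °C; Et3N, −78 to 0 °C; cold aq. KHSO4 work-up; crude product used at once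
Reagents that add atoms: none
Why: In a Swern oxidation the aldehyde appears only after the oxidant has been consumed, and the α-formyl lactone should tautomerise to its conjugated enol, which erases the C5 stereocentre while the acetal centre is unaffected.

Step 5
Reactants: 7 (2R)-2-tert-butyl-5-(hydroxymethylidene)-1,3-dioxolan-4-one; 8 benzoyl chloride
Product: 9 (2R)-5-[(Z)-(benzoyloxy)methylidene]-2-tert-butyl-1,3-dioxolan-4-one
Conditions: 8 (1.1 equiv), Et3N, DMAP (cat.), CH2Cl2, −20 to 0 °C
Reagents that add atoms: none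
Why: O-Acylation (enol ester formation) of hydroxymethylene-lactone enolates is expected to occur from the extended enolate form with the enolate oxygen remote from the lactone carbonyl, which here corresponds to the (Z)-enol benzoate with benzoyloxy cis to the ring oxygen.

Step 6
Reactants: 10 (1E,3E)-buta-1,3-diene-1,4-diyl diacetate
Product: 12 (1E,3E)-1,4-bis(tert-butyldimethylsilyloxy)buta-1,3-diene, via dilithium dienediolate 11 (not isolated)
Conditions: MeLi (4.1 equiv), THF, −78 to 0 °C; then TBSCl (3 equiv), DMPU, −78 °C to rt; cold NaHCO3 work-up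
Reagents that add atoms: tert-butyldimethylsilyl chloride, CC(C)(C)[Si](C)(C)Cl
Why: Cleavage of the two enol acetates by MeLi should give the bis-enolate with retention of the (E,E)-geometry, and O-silylation of this lithium enolate gives the bis(silyl dienol ether).

Step 7
Reactants: 9 (2R)-5-[(Z)-(benzoyloxy)methylidene]-2-tert-butyl-1,3-dioxolan-4-one; 12 (1E,3E)-1,4-bis(tert-butyldimethylsilyloxy)buta-1,3-diene
Product: 13 (2R,5S,6R,9S,10S)-2-tert-butyl-6,9-bis(tert-butyldimethylsilyloxy)-4-oxo-1,3-dioxaspiro[4.5]dec-7-en-10-yl benzoate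
Conditions: 12 (2 equiv), BHT (cat.), toluene, 110 °C, sealed tube
Reagents that add atoms: none
Why: A concerted, suprafacial, normal-electron-demand Diels–Alder reaction between the electron-rich diene 12 and the lactone-activated exocyclic alkene of 9 should form C1–C2 and C5–C6 together, the diene termini becoming C2 and C5 and its central bond C3=C4. The closest known reactions are the thermal, carbonyl-exo cycloadditions of 2-tert-butyl-5-methylidene-1,3-dioxolan-4-ones and the all-cis cycloadditions of (E,E)-1,4-dioxygenated butadienes with vinylene carbonate. The cyclohexene closes by intermolecular [4+2] annulation, both ring bonds being made in this step, which leaves the dioxolanone spiro-fused at C1. C1 is set by approach of the diene to the alkene face anti to the acetal tert-butyl group, C6 by suprafacial transfer of the (Z)-geometry (O6 cis to O1), and C2 and C5 by the (E,E)-geometry of 12 together with endo placement of the two dienophile oxygens (lactone carbonyl exo), which puts both silyloxy groups cis to O1 and O6. The step needs facial and endo/exo selectivity but no regiocontrol because 12 is symmetric; the first should come from the rigid acetal ring and the second from the carbonyl-exo preference of α-oxygenated alkylidene lactones, reinforced by the enol ester oxygen.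

Step 8
Reactants: 13 spiro cycloadduct
Product: 14 (1S,2R,5S,6S)-2,5-bis(tert-butyldimethylsilyloxy)-1-(hydroxymethyl)cyclohex-3-ene-1,6-diol
Conditions: LiAlH4 (3 equiv), THF, −20 to 0 °C; aq. NaOH work-up
Reagents that add atoms: none
Why: Hydride reduction of the lactone carbonyl to C7H2OH should collapse the acetal and free O1, and the C6 benzoate is cleaved reductively, while the secondary allylic silyl ethers are inert at this temperature and no stereocentre is touched.

Step 9
Reactants: 14 triol; 8 benzoyl chloride
Product: 15 [(1S,2R,5S,6S)-2,5-bis(tert-butyldimethylsilyloxy)-1,6-dihydroxycyclohex-3-en-1-yl]methyl benzoate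
Conditions: 8 (1.05 equiv), pyridine, CH2Cl2, −40 to −10 °C
Reagents that add atoms: none
Why: Selective esterification of the primary hydroxyl is expected because the C6 hydroxyl is a hindered secondary one and the C1 hydroxyl is tertiary.

Step 10
Reactants: 15 C7 monobenzoate
Product: 16 [(1S,2R,5S,6S)-2,5-bis(tert-butyldimethylsilyloxy)-1,6-(isopropylidenedioxy)cyclohex-3-en-1-yl]methyl benzoate
Conditions: 2-methoxypropene (3 equiv), pyridinium p-toluenesulfonate (cat.), CH2Cl2, 0 °C to rt
Reagents that add atoms: 2-methoxypropene, COC(C)=C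
Why: Acid-catalysed ketalisation of the cis C1/C6 diol should give the cis-fused dioxolane under mild aprotic conditions that spare the silyl ethers and the benzoate.

Step 11
Reactants: 16 acetonide
Product: 17 [(1R,2R,5S,6S)-2,5-dihydroxy-1,6-(isopropylidenedioxy)cyclohex-3-en-1-yl]methyl benzoate
Conditions: Bu4NF (3 equiv), AcOH (3 equiv), THF, 0 °C to rt
Reagents that add atoms: none
Why: Fluoride-mediated silyl ether cleavage buffered with acetic acid should limit alkoxide-driven benzoyl migration, and an O7-to-O2 shift would in any case be corrected when all free hydroxyls are benzoylated in the next step.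

Step 12
Reactants: 17 diol; 8 benzoyl chloride
Product: 18 [(1R,2R,5S,6S)-2,5-bis(benzoyloxy)-1,6-(isopropylidenedioxy)cyclohex-3-en-1-yl]methyl benzoate
Conditions: 8 (3 equiv), pyridine, DMAP (cat.), CH2Cl2, 0 °C to rt
Reagents that add atoms: none
Why: DMAP-catalysed acylation of the two allylic secondary alcohols completes the tribenzoate with no other free hydroxyl present.

Step 13
Reactants: 18 tribenzoate acetonide
Product: 19 [(1S,2R,5S,6S)-2,5-bis(benzoyloxy)-1,6-dihydroxycyclohex-3-en-1-yl]methyl benzoate
Conditions: TFA/H2O (4:1), CH2Cl2, 0 °C, short reaction time; neutral work-up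
Reagents that add atoms: none
Why: Acid-catalysed ketal hydrolysis in cold aqueous trifluoroacetic acid should free O1 and O6 while benzoate esters are stable and acyl migration is slow.

**Compound list**

1 | O-benzyl-D-serine, (2R)-2-amino-3-(benzyloxy)propanoic acid | N[C@H](COCc1ccccc1)C(=O)O | starting material
2 | (2R)-3-(benzyloxy)-2-hydroxypropanoic acid | O[C@H](COCc1ccccc1)C(=O)O | intermediate
3 | pivalaldehyde (2,2-dimethylpropanal) | CC(C)(C)C=O | starting material
4 | (2R,5R)-5-[(benzyloxy)methyl]-2-tert-butyl-1,3-dioxolan-4-one (tert-butyl and CH2OBn cis) | O=C1[C@@H](COCc2ccccc2)O[C@@H](C(C)(C)C)O1 | intermediate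
5 | (2R,5R)-2-tert-butyl-5-(hydroxymethyl)-1,3-dioxolan-4-one | O=C1[C@@H](CO)O[C@@H](C(C)(C)C)O1 | intermediate
6 | (2R,5R)-2-tert-butyl-5-formyl-1,3-dioxolan-4-one (aldehyde tautomer) | O=C1[C@@H](C=O)O[C@@H](C(C)(C)C)O1 | intermediate (not isolated)
7 | (2R)-2-tert-butyl-5-(hydroxymethylidene)-1,3-dioxolan-4-one (enol; C=C geometry labile) | O=C1C(=CO)O[C@@H](C(C)(C)C)O1 | intermediate
8 | benzoyl chloride | O=C(Cl)c1ccccc1 | starting material
9 | (2R)-5-[(Z)-(benzoyloxy)methylidene]-2-tert-butyl-1,3-dioxolan-4-one (benzoyloxy cis to ring oxygen) | O=C1/C(O[C@@H](C(C)(C)C)O1)=C/OC(=O)c1ccccc1 | intermediate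
10 | (1E,3E)-buta-1,3-diene-1,4-diyl diacetate | CC(=O)O/C=C/C=C/OC(C)=O | starting material
11 | dilithium (1E,3E)-buta-1,3-diene-1,4-diolate | [Li+].[Li+].[O-]/C=C/C=C/[O-] | intermediate (not isolated)
12 | (1E,3E)-1,4-bis(tert-butyldimethylsilyloxy)buta-1,3-diene | CC(C)(C)[Si](C)(C)O/C=C/C=C/O[Si](C)(C)C(C)(C)C | intermediate
13 | (2R,5S,6R,9S,10S)-2-tert-butyl-6,9-bis(tert-butyldimethylsilyloxy)-4-oxo-1,3-dioxaspiro[4.5]dec-7-en-10-yl benzoate (spiro cycloadduct; O1, O2, O5, O6 all cis, tert-butyl anti to C2) | O=C2[C@@]1(O[C@@H](C(C)(C)C)O2)[C@H](O[Si](C)(C)C(C)(C)C)C=C[C@H](O[Si](C)(C)C(C)(C)C)[C@@H]1OC(=O)c1ccccc1 | intermediate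
14 | (1S,2R,5S,6S)-2,5-bis(tert-butyldimethylsilyloxy)-1-(hydroxymethyl)cyclohex-3-ene-1,6-diol | OC[C@@]1(O)[C@H](O[Si](C)(C)C(C)(C)C)C=C[C@H](O[Si](C)(C)C(C)(C)C)[C@@H]1O | intermediate
15 | [(1S,2R,5S,6S)-2,5-bis(tert-butyldimethylsilyloxy)-1,6-dihydroxycyclohex-3-en-1-yl]methyl benzoate | O=C(OC[C@@]1(O)[C@H](O[Si](C)(C)C(C)(C)C)C=C[C@H](O[Si](C)(C)C(C)(C)C)[C@@H]1O)c1ccccc1 | intermediate
16 | [(1S,2R,5S,6S)-2,5-bis(tert-butyldimethylsilyloxy)-1,6-(isopropylidenedioxy)cyclohex-3-en-1-yl]methyl benzoate | O=C(OC[C@@]1(O2)[C@H](O[Si](C)(C)C(C)(C)C)C=C[C@H](O[Si](C)(C)C(C)(C)C)[C@@H]1OC2(C)C)c1ccccc1 | intermediate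
17 | [(1R,2R,5S,6S)-2,5-dihydroxy-1,6-(isopropylidenedioxy)cyclohex-3-en-1-yl]methyl benzoate | O=C(OC[C@@]1(O2)[C@H](O)C=C[C@H](O)[C@@H]1OC2(C)C)c1ccccc1 | intermediate
18 | [(1R,2R,5S,6S)-2,5-bis(benzoyloxy)-1,6-(isopropylidenedioxy)cyclohex-3-en-1-yl]methyl benzoate | O=C(OC[C@@]1(O2)[C@H](OC(=O)c3ccccc3)C=C[C@H](OC(=O)c3ccccc3)[C@@H]1OC2(C)C)c1ccccc1 | intermediate
19 | [(1S,2R,5S,6S)-2,5-bis(benzoyloxy)-1,6-dihydroxycyclohex-3-en-1-yl]methyl benzoate | O=C(OC[C@@]1(O)[C@H](OC(=O)c2ccccc2)C=C[C@H](OC(=O)c2ccccc2)[C@@H]1O)c1ccccc1 | target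

**Count**

Total steps: 13. Longest linear sequence: 12 steps (1 to 19 through steps 1–5 and 7–13); the diene branch is step 6.

**Steps most likely to fail**

Step 7. The trisubstituted, doubly oxygenated alkene of 9 may react too slowly at temperatures the silyl dienol ether tolerates, so that diene decomposition or loss of endo control takes over. The fallback sets out from 11 and 9 and rejoins the route at 17. The dienediolate 11 would be trapped with iPr3SiOTf to give (1E,3E)-1,4-bis(triisopropylsilyloxy)buta-1,3-diene F1, whose enol ethers withstand a Lewis acid. The cycloaddition with 9 would then be driven by Me2AlCl coordination to the lactone carbonyl (CH2Cl2, −78 to −30 °C). This polar, asynchronous variant is expected to keep the anti-tert-butyl and carbonyl-exo preferences and to give the bis(triisopropylsilyl) cycloadduct F2. LiAlH4 reduction as in step 8 would give the bis(triisopropylsilyl) triol F3, selective O7 benzoylation with 8 the bis(triisopropylsilyl) C7 benzoate F4, and ketalisation with 2-methoxypropene the bis(triisopropylsilyl) acetonide F5. Bu4NF would then remove both silyl groups and give 17.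

Step 4. The enolised formyl lactone may be lost through reaction with residual activated DMSO or through self-condensation before it is acylated, and the subsequent O-acylation could deliver the wrong enol geometry. The fallback sets out from 5 and 8 and rejoins at 9 without passing through an aldehyde or free enol. Alcohol 5 would be benzoylated with 8 (pyridine, DMAP) to (2R,5R)-5-(benzoyloxymethyl)-2-tert-butyl-1,3-dioxolan-4-one F6. Wohl–Ziegler bromination (NBS, AIBN, PhCF3, reflux) at the captodative C5–H, the position that reacts in 5-alkyl dioxolanones of this type, would give (2S,5S)-5-(benzoyloxymethyl)-5-bromo-2-tert-butyl-1,3-dioxolan-4-one F7. Dehydrobromination with Et3N (CH2Cl2, 0 °C) toward the only β-hydrogens would then form the exocyclic enol benzoate 9.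

Step 13. Under the acidic hydrolysis, benzoyl groups may migrate onto the liberated C1/C6 hydroxyls, or the hindered cis-fused ketal may cleave incompletely. The fallback sets out from 15 and rejoins at 19, replacing the ketal by an ester on O6 alone. Steglich esterification of the secondary C6 hydroxyl of 15 with levulinic acid (DIC, DMAP; the tertiary C1 hydroxyl should not acylate) would give the O6 levulinate F8. HF·pyridine (THF/pyridine) would remove both silyl groups under non-basic conditions to give the diol levulinate F9, and benzoylation with 8 (pyridine, DMAP) would give the tribenzoate levulinate F10. Hydrazine acetate (pyridine/AcOH, rt) would then cleave only the keto ester and give 19 without exposure to strong acid.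

Further compounds
F1 | step 7 | (1E,3E)-1,4-bis(triisopropylsilyloxy)buta-1,3-diene | CC(C)[Si](C(C)C)(C(C)C)O/C=C/C=C/O[Si](C(C)C)(C(C)C)C(C)C
F2 | step 7 | bis(triisopropylsilyl) cycloadduct (silyl analogue of 13) | O=C2[C@@]1(O[C@@H](C(C)(C)C)O2)[C@H](O[Si](C(C)C)(C(C)C)C(C)C)C=C[C@H](O[Si](C(C)C)(C(C)C)C(C)C)[C@@H]1OC(=O)c1ccccc1
F3 | step 7 | bis(triisopropylsilyl) triol (silyl analogue of 14) | OC[C@@]1(O)[C@H](O[Si](C(C)C)(C(C)C)C(C)C)C=C[C@H](O[Si](C(C)C)(C(C)C)C(C)C)[C@@H]1O
F4 | step 7 | bis(triisopropylsilyl) C7 benzoate (silyl analogue of 15) | O=C(OC[C@@]1(O)[C@H](O[Si](C(C)C)(C(C)C)C(C)C)C=C[C@H](O[Si](C(C)C)(C(C)C)C(C)C)[C@@H]1O)c1ccccc1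
F5 | step 7 | bis(triisopropylsilyl) acetonide (silyl analogue of 16) | O=C(OC[C@@]1(O2)[C@H](O[Si](C(C)C)(C(C)C)C(C)C)C=C[C@H](O[Si](C(C)C)(C(C)C)C(C)C)[C@@H]1OC2(C)C)c1ccccc1
F6 | step 4 | (2R,5R)-5-(benzoyloxymethyl)-2-tert-butyl-1,3-dioxolan-4-one | O=C1[C@@H](COC(=O)c2ccccc2)O[C@@H](C(C)(C)C)O1
F7 | step 4 | (2S,5S)-5-(benzoyloxymethyl)-5-bromo-2-tert-butyl-1,3-dioxolan-4-one (bromine anti to tert-butyl) | O=C1[C@@](Br)(COC(=O)c2ccccc2)O[C@@H](C(C)(C)C)O1
F8 | step 13 | O6 levulinate of 15 | O=C(OC[C@@]1(O)[C@H](O[Si](C)(C)C(C)(C)C)C=C[C@H](O[Si](C)(C)C(C)(C)C)[C@@H]1OC(=O)CCC(C)=O)c1ccccc1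
F9 | step 13 | diol levulinate (C2/C5 hydroxyls free) | O=C(OC[C@@]1(O)[C@H](O)C=C[C@H](O)[C@@H]1OC(=O)CCC(C)=O)c1ccccc1
F10 | step 13 | tribenzoate levulinate | O=C(OC[C@@]1(O)[C@H](OC(=O)c2ccccc2)C=C[C@H](OC(=O)c2ccccc2)[C@@H]1OC(=O)CCC(C)=O)c1ccccc1
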